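**Strategy.** The route rests on cleaving a ring, not closing one. The target's C1 ketone and C6 carbinol sit 1,6 across the ten-membered ring, so the macrocycle is treated as a cyclohexane (C1–C6) carrying two alkenyl arms. An anionic oxy-Cope ring expansion of a trans-1-isopropenyl-2-(Z-alkoxyvinyl)cyclohexanol, built on (2R,3R)-3-methylcyclohexenone oxide, breaks C1–C6 and forms C8–C9. In one operation it gives the ten-membered ring, the C1 carbonyl (as enolate), the C6 oxygen (as enol ether) and C8 by chair-controlled chirality transfer. The six-membered ring has already fixed the cis C4–C5 epoxide.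

Key step: step 10

Assumption: all ring compounds carry the atom numbers of the target (germacrane numbering: C1 ketone, C4–C5 epoxide, C6 lactone carbinol, C7=C11, C8 acyloxy, C10 methyl, C12 lactone carbonyl, C13 CH2OAc); in this numbering the target is 4R,5S,6S,8S,10R.
Remark: compound 27 (free C8–OH, C1 ketone) can equilibrate with its transannular hemiketal; it is acylated through the open form.

Step 1
Reactants: 1 3-methylcyclohex-2-en-1-one
Product: 2 (2R,3R)-2,3-epoxy-3-methylcyclohexanone
Conditions: 50% aq. H2O2, 9-amino-9-deoxy-epi-cinchona primary amine·2 TFA (10 mol %; the pseudoenantiomer that gives the 2R,3R oxide), dioxane, 50 °C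
Reagents that add atoms: hydrogen peroxide, OO
Why: Amine-catalysed asymmetric Weitz–Scheffer epoxidation via the chiral iminium ion sets C4 and C5 in the absolute sense of the target, and the six-membered ring forces the cis (Z-derived) epoxide.

Step 2
Reactants: 2 (2R,3R)-2,3-epoxy-3-methylcyclohexanone
Product: 3 6-hydroxy-2,3-epoxy-3-methylcyclohexanone (target C1–OH, both epimers)
Conditions: LiHMDS, THF, −78 °C; trans-2-(phenylsulfonyl)-3-phenyloxaziridine, −78 °C; AcOH
Reagents that add atoms: trans-2-(phenylsulfonyl)-3-phenyloxaziridine, O=S(=O)(c1ccccc1)N1OC1c1ccccc1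
Why: The kinetic α′-enolate (the epoxide C–H is not removed) is hydroxylated by the Davis oxaziridine (enolate oxidation); the new carbinol centre is uncontrolled and is erased in step 8.

Step 3
Reactants: 3 6-hydroxy-2,3-epoxy-3-methylcyclohexanone
Product: 4 6-(tert-butyldimethylsilyloxy)-2,3-epoxy-3-methylcyclohexanone
Conditions: TBSCl, imidazole, DMF, 23 °C
Reagents that add atoms: tert-butyldimethylsilyl chloride, CC(C)(C)[Si](C)(C)Cl
Why: Standard silylation of a secondary alcohol, needed so that only the tertiary alkoxide of step 6 is methylated.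

Step 4
Reactants: 5 4-methoxybenzyl alcohol
Product: 6 4-methoxybenzyl vinyl ether
Conditions: ethyl vinyl ether (solvent), Pd(OAc)2 (2 mol %), 1,10-phenanthroline (2 mol %), 23 → 40 °C
Reagents that add atoms: ethyl vinyl ether, C=COCC
Why: Pd(II)-catalysed transfer vinylation (transetherification) of a primary alcohol.

Step 5
Reactants: 6 4-methoxybenzyl vinyl ether
Product: 8 (Z)-2-bromovinyl 4-methoxybenzyl ether, via dibromo ether 7 (not isolated)
Conditions: Br2, CH2Cl2, −78 °C; then DBU, −78 → 23 °C
Reagents that add atoms: bromine, BrBr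
Why: Bromine addition to the enol ether and loss of HBr from the α-bromo ether (the bromination–dehydrobromination route used for the commercial ethyl analogue) should give mainly the Z-bromovinyl ether.

Step 6
Reactants: 8 (Z)-2-bromovinyl 4-methoxybenzyl ether; 4 6-(tert-butyldimethylsilyloxy)-2,3-epoxy-3-methylcyclohexanone
Product: 11 tertiary methyl ether (C6: OMe cis and Z-alkoxyvinyl trans to the epoxide oxygen; C1–OTBS), via vinyllithium 9 (not isolated), via lithium alkoxide 10 (not isolated)
Conditions: 8, t-BuLi (2 equiv), Et2O, −78 °C; then 4, THF, −78 °C; then MeOTf, −78 → −20 °C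
Reagents that add atoms: methyl trifluoromethanesulfonate, COS(=O)(=O)C(F)(F)F
Why: Br/Li exchange with retention gives the configurationally stable Z-β-alkoxyvinyllithium, which adds to the ketone anti to the epoxide oxygen (the usual facial bias of 2,3-epoxycyclohexanones), and the tertiary alkoxide is O-methylated cold, before the neighbouring silyl group can migrate.

Step 7
Reactants: 11 tertiary methyl ether
Product: 12 C1 alcohol
Conditions: TBAF, THF, 0 °C
Reagents that add atoms: none
Why: Fluoride cleavage of the secondary silyl ether; the alkyl enol ether and the epoxide are inert.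

Step 8
Reactants: 12 C1 alcohol
Product: 13 α-methoxy ketone (C1=O, C6 quaternary)
Conditions: Dess–Martin periodinane, pyridine, CH2Cl2, 0 °C
Reagents that add atoms: none
Why: Buffered Dess–Martin oxidation of the secondary alcohol removes the uncontrolled C1 centre without touching the acid-labile 3-alkoxyallyl ether.

Step 9
Reactants: 13 α-methoxy ketone
Product: 14 trans-1-isopropenyl-2-(Z-alkoxyvinyl)cyclohexanol (isopropenyl trans to the alkenyl arm, OH trans to OMe)
Conditions: isopropenylmagnesium bromide, THF, −78 → −40 °C; H2O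
Reagents that add atoms: isopropenylmagnesium bromide, C=C(C)[Mg]Br
Why: Cram-chelate Grignard addition: Mg bridges the C1 carbonyl and the C6 methoxy oxygen, the alkenyl arm is then axial and the reagent enters from the opposite face, which gives the trans-dialkenyl arrangement required for a chair in step 10.

Step 10
Reactants: 14 trans-1-isopropenyl-2-(Z-alkoxyvinyl)cyclohexanol
Product: 17 ten-membered bis-enol ether (C1–OTBS enol ether, C6–OMe enol ether, 8S-OPMB, 4,5-epoxide), via potassium alkoxide 15 (not isolated), via potassium enolate 16 (not isolated)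
Conditions: KH, 18-crown-6, THF, 0 → 23 °C; then TBSCl, −78 → 0 °C
Reagents that add atoms: tert-butyldimethylsilyl chloride, CC(C)(C)[Si](C)(C)Cl
Why: Deprotonation gives alkoxide 15, whose 3-oxido-1,5-diene (C9=C10–C1(O−)–C6–C7=C8) undergoes the anionic oxy-Cope [3,3] shift: C1–C6 of the cyclohexane breaks as C8–C9 forms, and C1 emerges as enolate 16, which is O-silylated. The closest known reaction is the anionic oxy-Cope ring expansion of trans-1,2-dialkenylcyclohexanols to cyclodec-5-enones. The ten-membered ring arises by four-atom ring expansion through a chair-like transition state with both alkenyl arms equatorial on the half-chair cyclohexane, which places the ring carbons trans across both new enol double bonds and leaves the cis-epoxide untouched. The only new stereocentre, C8, is set by that chair: the Z-alkoxy group sits axial on the forming bond, and with the C1/C6 configurations relayed from the epoxide (steps 6 and 9) this corresponds to 8S. The step needs chair over boat, and [3,3] shift over attack of the alkoxide on the epoxide or β-elimination. The trans-diequatorial arms secure the chair, the charge ends on C1 whose enolate has no β-leaving group, and O6 is a non-migrating methyl ether so that C6 emerges as a neutral enol ether that is easily told apart from the C1 silyl enol ether.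

Step 11
Reactants: 17 ten-membered bis-enol ether
Product: 18 α,β-epoxy ketone (C6=O, C7H2; C1 silyl enol ether kept)
Conditions: oxalic acid (0.1 M aq.), THF, 0 °C
Reagents that add atoms: water, O
Why: Acid hydrolysis of the trisubstituted methyl enol ether (C7 protonation, hemiketal collapse) is far faster than that of the hindered tetrasubstituted TBS enol ether, which stays as a mask for the C1 ketone.

Step 12
Reactants: 19 ethyl bromopyruvate
Product: 20 ethyl 3-acetoxy-2-oxopropanoate
Conditions: KOAc, acetone, 0 → 23 °C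
Reagents that add atoms: potassium acetate, CC(=O)[O-].[K+]
Why: SN2 displacement of the activated α-keto bromide by acetate supplies C11, C12 and C13 with the C13 acetate already in place.

Step 13
Reactants: 18 α,β-epoxy ketone; 20 ethyl 3-acetoxy-2-oxopropanoate
Product: 22 aldol adduct (C7–C11 bond; C11 bears OH, CO2Et and CH2OAc), via lithium enolate 21 (not isolated)
Conditions: LDA, THF, −78 °C; then 20, −78 °C; AcOH
Reagents that add atoms: none
Why: C7 is the only enolisable position (C1 is masked, C5 is an epoxide carbon) and its lithium enolate adds to the highly electrophilic α-keto ester carbonyl (aldol addition); the C7 and C11 configurations do not matter because both carbons become sp2 in step 15.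

Step 14
Reactants: 22 aldol adduct
Product: 24 α-hydroxy-γ-lactone (6,12-olide, 6S), via hydroxy ester 23 (not isolated)
Conditions: Zn(BH4)2, Et2O, −30 °C; then PPTS (cat.), CH2Cl2, 23 °C
Reagents that add atoms: none
Why: Chelation-controlled reduction of the α,β-epoxy ketone (Zn bridging C=O and epoxide O, hydride from the open face) should give the anti epoxy alcohol, which is 6S, and the γ-hydroxy ester then lactonises onto C12.

Step 15
Reactants: 24 α-hydroxy-γ-lactone
Product: 25 butenolide (C7=C11, C13–OAc, 8-OPMB, C1 silyl enol ether)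
Conditions: Martin sulfurane, CH2Cl2, 0 → 23 °C
Reagents that add atoms: none
Why: Dehydration of the tertiary α-hydroxy lactone through its alkoxysulfonium ion with loss of H-7 gives the conjugated tetrasubstituted butenolide, whose ring fixes C12 cis to C6 and C13 cis to C8; the neighbouring C13 acetate can assist ionisation where H-7 is not antiperiplanar.

Step 16
Reactants: 25 butenolide
Product: 26 C1 ketone (10R; 8-OPMB)
Conditions: HF·pyridine, pyridine, THF, 0 °C
Reagents that add atoms: none
Why: Protodesilylation of the silyl enol ether; the proton should reach C10 from the exposed outer face of the enol ether (the inner face is blocked by the ring), which in the conformation inherited from the chair of step 10 corresponds to 10R, and base is avoided from here on because C10–H and C6–H are both labile.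

Step 17
Reactants: 26 C1 ketone
Product: 27 C8 alcohol
Conditions: DDQ, CH2Cl2/pH 7 buffer, 0 → 23 °C
Reagents that add atoms: none
Why: Oxidative cleavage of the p-methoxybenzyl ether under neutral conditions that spare the epoxide, the allylic acetate and the butenolide.

Step 18
Reactants: 28 methyl 2-(hydroxymethyl)acrylate
Product: 29 methyl 2-[(tert-butyldimethylsilyloxy)methyl]acrylate
Conditions: TBSCl, imidazole, CH2Cl2, 0 → 23 °C
Reagents that add atoms: tert-butyldimethylsilyl chloride, CC(C)(C)[Si](C)(C)Cl
Why: Standard silylation of the primary alcohol.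

Step 19
Reactants: 29 methyl 2-[(tert-butyldimethylsilyloxy)methyl]acrylate
Product: 30 2-[(tert-butyldimethylsilyloxy)methyl]acrylic acid
Conditions: LiOH, THF/H2O, 0 °C; then 1 M HCl to pH 4
Reagents that add atoms: lithium hydroxide, [Li+].[OH-]
Why: Saponification of the methyl ester; the primary silyl ether survives cold hydroxide and brief mild acid.

Step 20
Reactants: 27 C8 alcohol; 30 2-[(tert-butyldimethylsilyloxy)methyl]acrylic acid
Product: 31 C8 ester (silyl-protected target)
Conditions: EDC·HCl, DMAP (cat.), CH2Cl2, 0 → 23 °C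
Reagents that add atoms: none
Why: Steglich esterification of the secondary alcohol with retention at C8; DMAP is kept catalytic and cold to avoid acetyl migration from O13 and epimerisation at C10.

Step 21
Reactants: 31 C8 ester
Product: 32 target CNP0258719.1
Conditions: HF·pyridine, pyridine, THF, 0 → 23 °C
Reagents that add atoms: none
Why: Buffered HF removes the primary silyl ether without touching the epoxide, the acetate or the two unsaturated esters.

Compound list
1 | 3-methylcyclohex-2-en-1-one | CC1=CC(=O)CCC1 | starting material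
2 | (2R,3R)-2,3-epoxy-3-methylcyclohexanone (carbonyl = C6, epoxide = C5/C4) | C1CC[C@@]2(C)O[C@H]2C1=O | intermediate
3 | 6-hydroxy-(2R,3R)-2,3-epoxy-3-methylcyclohexanone, both C1 epimers | OC1CC[C@@]2(C)O[C@H]2C1=O | intermediate
4 | TBS ether of 3 | CC(C)(C)[Si](C)(C)OC1CC[C@@]2(C)O[C@H]2C1=O | intermediate
5 | 4-methoxybenzyl alcohol | COc1ccc(CO)cc1 | starting material
6 | 4-methoxybenzyl vinyl ether | C=COCc1ccc(OC)cc1 | intermediate
7 | 1,2-dibromoethyl 4-methoxybenzyl ether | BrCC(Br)OCc1ccc(OC)cc1 | intermediate
8 | (Z)-2-bromovinyl 4-methoxybenzyl ether | Br/C=C\OCc1ccc(OC)cc1 | intermediate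
9 | (Z)-2-(4-methoxybenzyloxy)vinyllithium | [Li]/C=C\OCc1ccc(OC)cc1 | intermediate
10 | lithium alkoxide from addition of 9 to 4 (alkenyl trans to the epoxide O) | CC(C)(C)[Si](C)(C)OC1CC[C@@]2(C)O[C@H]2[C@]1([O-])/C=C\OCc1ccc(OC)cc1.[Li+] | intermediate
11 | epoxycyclohexane with C6(OMe)(Z-CH=CH–OPMB), OMe cis to the epoxide O, and C1–OTBS (C1 epimers) | CC(C)(C)[Si](C)(C)OC1CC[C@@]2(C)O[C@H]2[C@]1(OC)/C=C\OCc1ccc(OC)cc1 | intermediate
12 | C1 alcohol from 11 (C1 epimers) | OC1CC[C@@]2(C)O[C@H]2[C@]1(OC)/C=C\OCc1ccc(OC)cc1 | intermediate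
13 | α-methoxy ketone (C1=O) | O=C1CC[C@@]2(C)O[C@H]2[C@]1(OC)/C=C\OCc1ccc(OC)cc1 | intermediate
14 | tertiary alcohol: C1(OH)(isopropenyl), isopropenyl trans to the C6 alkenyl arm, OH trans to OMe and to the epoxide O | C=C(C)[C@@]1(O)CC[C@@]2(C)O[C@H]2[C@]1(OC)/C=C\OCc1ccc(OC)cc1 | intermediate
15 | potassium alkoxide of 14 | C=C(C)[C@@]1([O-])CC[C@@]2(C)O[C@H]2[C@]1(OC)/C=C\OCc1ccc(OC)cc1.[K+] | intermediate
16 | potassium C1 enolate of the ring-expanded ketone | C1[C@@]2(C)O[C@H]2/C(OC)=C/[C@@H](OCc2ccc(OC)cc2)C/C(C)=C([O-])/C1.[K+] | intermediate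
17 | ten-membered bis-enol ether: C1(OTBS)=C10(Me), C6(OMe)=C7, 8S-OPMB, 4,5-cis-epoxide; ring carbons trans across both C=C | C1[C@@]2(C)O[C@H]2/C(OC)=C/[C@@H](OCc2ccc(OC)cc2)C/C(C)=C(O[Si](C)(C)C(C)(C)C)/C1 | intermediate
18 | α,β-epoxy ketone: C6=O, C7H2, C1 TBS enol ether, 8S-OPMB | COc1ccc(CO[C@H]2C/C(C)=C(O[Si](C)(C)C(C)(C)C)/CC[C@@]3(C)O[C@H]3C(=O)C2)cc1 | intermediate
19 | ethyl bromopyruvate | CCOC(=O)C(=O)CBr | starting material
20 | ethyl 3-acetoxy-2-oxopropanoate | CCOC(=O)C(=O)COC(C)=O | intermediate
21 | lithium C6/C7 enolate of 18 | COc1ccc(CO[C@H]2C/C(C)=C(O[Si](C)(C)C(C)(C)C)/CC[C@@]3(C)O[C@H]3C([O-])=C2)cc1.[Li+] | intermediate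
22 | aldol adduct: C7–C11(OH)(CO2Et)(CH2OAc), C7 and C11 as mixtures | COc1ccc(CO[C@H]2C/C(C)=C(O[Si](C)(C)C(C)(C)C)/CC[C@@]3(C)O[C@H]3C(=O)C2C(O)(COC(C)=O)C(=O)OCC)cc1 | intermediate
23 | 6S alcohol of 22 (hydroxy ester) | COc1ccc(CO[C@H]2C/C(C)=C(O[Si](C)(C)C(C)(C)C)/CC[C@@]3(C)O[C@H]3[C@@H](O)C2C(O)(COC(C)=O)C(=O)OCC)cc1 | intermediate
24 | 11-hydroxy-6,12-olide (saturated lactone, 6S, C11–OH, C13–OAc) | COc1ccc(CO[C@H]2C/C(C)=C(O[Si](C)(C)C(C)(C)C)/CC[C@@]3(C)O[C@H]3[C@H]3OC(=O)C(O)(COC(C)=O)C32)cc1 | intermediate
25 | 13-acetoxy-8-(PMB-oxy)-1-(TBS-oxy)-4,5-epoxygermacra-1(10),7(11)-dien-6,12-olide | COc1ccc(CO[C@H]2C/C(C)=C(O[Si](C)(C)C(C)(C)C)/CC[C@@]3(C)O[C@H]3[C@H]3OC(=O)C(COC(C)=O)=C32)cc1 | intermediate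
26 | 13-acetoxy-8-(PMB-oxy)-1-oxo-4,5-epoxygermacr-7(11)-en-6,12-olide (10R) | COc1ccc(CO[C@H]2C[C@@H](C)C(=O)CC[C@@]3(C)O[C@H]3[C@H]3OC(=O)C(COC(C)=O)=C32)cc1 | intermediate
27 | 13-acetoxy-8-hydroxy-1-oxo-4,5-epoxygermacr-7(11)-en-6,12-olide | O[C@H]1C[C@@H](C)C(=O)CC[C@@]2(C)O[C@H]2[C@H]2OC(=O)C(COC(C)=O)=C12 | intermediate
28 | methyl 2-(hydroxymethyl)acrylate | C=C(CO)C(=O)OC | starting material
29 | methyl 2-[(tert-butyldimethylsilyloxy)methyl]acrylate | C=C(CO[Si](C)(C)C(C)(C)C)C(=O)OC | intermediate
30 | 2-[(tert-butyldimethylsilyloxy)methyl]acrylic acid | C=C(CO[Si](C)(C)C(C)(C)C)C(=O)O | intermediate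
31 | 8-O-{2-[(TBS-oxy)methyl]acryloyl} ester of 27 | C=C(CO[Si](C)(C)C(C)(C)C)C(=O)O[C@H]1C[C@@H](C)C(=O)CC[C@@]2(C)O[C@H]2[C@H]2OC(=O)C(COC(C)=O)=C12 | intermediate
32 | CNP0258719.1 | C=C(CO)C(=O)O[C@H]1C[C@@H](C)C(=O)CC[C@@]2(C)O[C@H]2[C@H]2OC(=O)C(COC(C)=O)=C12 | target

Total step count: 21 (16 on the main line; 5 for the three building blocks 8, 20 and 30).
Longest linear sequence: 16 steps (steps 1–3, 6–11, 13–17, 20, 21).

Steps most likely to fail

Step 10 (key step). The naked tertiary alkoxide may attack the C4–C5 epoxide across the ring, or the shift may pass in part through a boat so that C8 forms as a mixture. The fallback removes the charge. Starting from 14, the tertiary alcohol would be silylated (TBSOTf, 2,6-lutidine) to the tertiary silyl ether F1. Heating F1 in toluene (sealed tube, about 180 °C, BSA as acid scavenger) should bring about the neutral siloxy-Cope shift through the same chair and give the bis-enol ether 17 directly, where the route is rejoined.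

Step 15. The elimination may run towards C13 (enol acetate), or fail for those C7/C11 diastereomers of 24 that lack an antiperiplanar H-7. The fallback builds the butenolide with no tertiary alcohol and no stereochemical demand. Starting from 18, the lithium enolate would be added to ethyl glyoxylate to give the aldol F2. Zn(BH4)2 reduction and lactonisation would give the secondary α-hydroxy lactone F3. Dess–Martin oxidation would give the α-keto lactone, which exists as the enol F4 with C7 and C11 both sp2. Tf2O/2,6-lutidine would give the enol triflate F5, and Stille coupling with (tributylstannyl)methanol (Pd(PPh3)4, LiCl, dioxane) the hydroxymethyl butenolide F6. Acetylation (Ac2O, pyridine) returns to 25.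

Step 16. Protonation of the enol ether may be poorly face-selective or give the 10-epimer. The fallback delivers the C10 hydrogen under reagent control. Starting from 25, Saegusa–Ito oxidation (Pd(OAc)2, MeCN) would give the Δ9-enone F7. Hydrogenation of its C9=C10 bond with a chiral Ir–P,N catalyst matched to the 10R face (the tetrasubstituted butenolide alkene is inert) returns to 26.

Further compounds
F1 | step 10 | tertiary TBS ether of 14 | C=C(C)[C@@]1(O[Si](C)(C)C(C)(C)C)CC[C@@]2(C)O[C@H]2[C@]1(OC)/C=C\OCc1ccc(OC)cc1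
F2 | step 15 | glyoxylate aldol of 18: C7–CH(OH)CO2Et, C7 and C11 as mixtures | COc1ccc(CO[C@H]2C/C(C)=C(O[Si](C)(C)C(C)(C)C)/CC[C@@]3(C)O[C@H]3C(=O)C2C(O)C(=O)OCC)cc1
F3 | step 15 | 11-hydroxy-6,12-olide without C13 (6S) | COc1ccc(CO[C@H]2C/C(C)=C(O[Si](C)(C)C(C)(C)C)/CC[C@@]3(C)O[C@H]3[C@H]3OC(=O)C(O)C32)cc1
F4 | step 15 | 11-hydroxybutenolide (enol of the α-keto lactone) | COc1ccc(CO[C@H]2C/C(C)=C(O[Si](C)(C)C(C)(C)C)/CC[C@@]3(C)O[C@H]3[C@H]3OC(=O)C(O)=C32)cc1
F5 | step 15 | butenolide 11-enol triflate | COc1ccc(CO[C@H]2C/C(C)=C(O[Si](C)(C)C(C)(C)C)/CC[C@@]3(C)O[C@H]3[C@H]3OC(=O)C(OS(=O)(=O)C(F)(F)F)=C32)cc1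
F6 | step 15 | 13-hydroxy butenolide (deacetyl 25) | COc1ccc(CO[C@H]2C/C(C)=C(O[Si](C)(C)C(C)(C)C)/CC[C@@]3(C)O[C@H]3[C@H]3OC(=O)C(CO)=C32)cc1
F7 | step 16 | Δ9-enone of 26 (C9=C10 geometry not defined, either serves) | COc1ccc(CO[C@H]2C=C(C)C(=O)CC[C@@]3(C)O[C@H]3[C@H]3OC(=O)C(COC(C)=O)=C32)cc1
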